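**Strategy**

Everything rests on disconnecting the C-alpha–O bond. C-alpha, the lone stereocentre, is the only enolisable carbon of the molecule: a CH2 lying between the ketone carbon on C1' of ring A and the benzylic CH2 of ring B. The achiral dihydrochalcone is therefore assembled first, with all three phenols as MOM ethers, by two successive bromine–lithium exchanges on a symmetric dibromide (prenylation, then Weinreb acylation). Its Z sodium enolate then accepts an oxygen atom from an enantiopure N-sulfonyloxaziridine, which in one operation forms the C–O bond and the (S) centre while leaving the prenyl alkene alone. Mild acid methanolysis finally releases the phenols.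

Key step: step 7

Assumption: the reagent antipode made from (1S)-(+)-10-camphorsulfonic acid is taken to deliver oxygen to the enolate face that gives the (S) carbinol, as it does with Z sodium enolates of simple aryl alkyl ketones; if the ortho-alkoxy group inverts the sense, the commercially available mirror-image reagent is used in the same step.

**Route**

Step 1
Reactants: 1 2-methylresorcinol
Product: 2 4,6-dibromo-2-methylbenzene-1,3-diol
Conditions: Br2 (2.05 equiv), CH2Cl2/AcOH, 0 °C → rt
Reagents that add atoms: bromine, BrBr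
Why: Electrophilic aromatic bromination is directed by both hydroxyls to C4 and C6 (each ortho to one OH and para to the other), while C5, meta to both, is left alone, so the symmetric dibromide is the only expected product.

Step 2
Reactants: 2 4,6-dibromo-2-methylbenzene-1,3-diol
Product: 3 1,5-dibromo-2,4-bis(methoxymethoxy)-3-methylbenzene
Conditions: NaH (2.5 equiv), THF/DMF, 0 °C; MOMCl (2.5 equiv), 0 °C → rt
Reagents that add atoms: chloromethyl methyl ether (MOMCl), COCCl
Why: Williamson-type O-alkylation of the two sodium phenoxides with the highly reactive α-chloro ether proceeds even at these doubly ortho-substituted oxygens and installs acetals that tolerate organolithium reagents and stabilise an adjacent aryllithium.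

Step 3
Reactants: 3 1,5-dibromo-2,4-bis(methoxymethoxy)-3-methylbenzene; 4 prenyl bromide
Product: 7 1-bromo-2,4-bis(methoxymethoxy)-3-methyl-5-(3-methylbut-2-en-1-yl)benzene, via aryllithium 5 (not isolated), via arylcopper 6 (not isolated)
Conditions: n-BuLi (1.0 equiv), THF, −78 °C; CuBr·SMe2 (1.05 equiv), −78 → −40 °C; 4 (1.3 equiv), −78 °C → rt
Reagents that add atoms: n-butyllithium, [Li]CCCC (lithium of 5 only); CuBr·SMe2, CSC.[Cu]Br (copper of 6 only)
Why: Bromine–lithium exchange on the symmetric dibromide can give only one monolithio species, which the ortho MOM ether stabilises and whose negative charge retards a second exchange, and after transmetalation the organocopper undergoes allylic substitution at the unhindered primary carbon of the allylic bromide.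

Step 4
Reactants: 8 3-(4-hydroxyphenyl)propanoic acid
Product: 9 3-(4-hydroxyphenyl)-N-methoxy-N-methylpropanamide
Conditions: MeNH(OMe)·HCl (1.2 equiv), EDC·HCl (1.2 equiv), HOBt (0.2 equiv), N-methylmorpholine (2.5 equiv), CH2Cl2/DMF, 0 °C → rt
Reagents that add atoms: N,O-dimethylhydroxylamine hydrochloride, CNOC.Cl
Why: Carbodiimide-mediated amide coupling through the benzotriazolyl ester works because the amine is far more nucleophilic than the free phenol, giving the N-methoxy-N-methylamide needed for a single addition of an organolithium.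

Step 5
Reactants: 9 3-(4-hydroxyphenyl)-N-methoxy-N-methylpropanamide
Product: 10 N-methoxy-3-[4-(methoxymethoxy)phenyl]-N-methylpropanamide
Conditions: MOMCl (1.5 equiv), i-Pr2NEt (2.0 equiv), CH2Cl2, 0 °C → rt
Reagents that add atoms: chloromethyl methyl ether (MOMCl), COCCl
Why: Base-mediated O-alkylation of the phenol with the α-chloro ether (acetal formation by nucleophilic substitution) masks the only acidic proton of the amide before it meets the aryllithium.

Step 6
Reactants: 7 1-bromo-2,4-bis(methoxymethoxy)-3-methyl-5-(3-methylbut-2-en-1-yl)benzene; 10 N-methoxy-3-[4-(methoxymethoxy)phenyl]-N-methylpropanamide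
Product: 13 1-[2,4-bis(methoxymethoxy)-3-methyl-5-(3-methylbut-2-en-1-yl)phenyl]-3-[4-(methoxymethoxy)phenyl]propan-1-one, via aryllithium 11 (not isolated), via lithium hemiaminal 12 (not isolated)
Conditions: 7 (1.1 equiv), n-BuLi (1.05 equiv), THF, −78 °C; 10 (1.0 equiv), −78 → 0 °C; sat. aq. NH4Cl
Reagents that add atoms: n-butyllithium, [Li]CCCC (lithium of 11 and 12 only)
Why: Weinreb ketone synthesis, in which the aryllithium from a second bromine–lithium exchange adds once to the amide and the five-membered lithium chelate 12 survives until the aqueous quench, so that no tertiary alcohol can form.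

Step 7
Reactants: 13 1-[2,4-bis(methoxymethoxy)-3-methyl-5-(3-methylbut-2-en-1-yl)phenyl]-3-[4-(methoxymethoxy)phenyl]propan-1-one
Product: 17 (2S)-1-[2,4-bis(methoxymethoxy)-3-methyl-5-(3-methylbut-2-en-1-yl)phenyl]-2-hydroxy-3-[4-(methoxymethoxy)phenyl]propan-1-one, via sodium Z-enolate 14 (not isolated), via hemiaminal sodium salt 15 (not isolated), via sodium alkoxide 16 (not isolated)
Conditions: NaN(SiMe3)2 (1.2 equiv), THF, −78 °C, 30 min; (+)-[(8,8-dichlorocamphoryl)sulfonyl]oxaziridine (1.5 equiv), THF, −78 °C; sat. aq. NH4Cl, −78 °C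
Reagents that add atoms: (+)-[(8,8-dichlorocamphoryl)sulfonyl]oxaziridine, CC1(C)[C@@H]2CC[C@]13CS(=O)(=O)N4O[C@@]34C2(Cl)Cl (oxygen of the new hydroxyl); NaN(SiMe3)2, C[Si](C)(C)[N-][Si](C)(C)C.[Na+] (sodium of 14, 15 and 16 only)
Why: NaN(SiMe3)2 deprotonates C-alpha, the only enolisable carbon, and allylic strain against ring A makes enolate 14 the Z isomer. Its α-carbon attacks the electrophilic oxaziridine oxygen in an SN2-type displacement on the N–O bond, and hemiaminal 15 fragments to the sulfonimine and alkoxide 16, which is the established asymmetric hydroxylation of aryl alkyl ketone enolates by enantiopure N-sulfonyloxaziridines. No ring is closed; only the C-alpha–O bond is formed. The new C-alpha centre is reagent-controlled: the camphor framework and the two chlorine atoms flanking the oxaziridine shield one approach to the planar enolate, and the antipode chosen should give (S). The step needs chemoselectivity over the prenyl alkene and a single oxidation, which the aprotic oxaziridine (no epoxidation of a trisubstituted alkene at −78 °C), the non-enolisable alkoxide 16 and the absence of any other acidic C–H provide. The aryl MOM ethers are inert to the amide base, and the cold NH4Cl quench guards the new centre against base-mediated epimerisation.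

Step 8
Reactants: 17 (2S)-1-[2,4-bis(methoxymethoxy)-3-methyl-5-(3-methylbut-2-en-1-yl)phenyl]-2-hydroxy-3-[4-(methoxymethoxy)phenyl]propan-1-one
Product: 18 Lespeflorin C5, (2S)-1-[2,4-dihydroxy-3-methyl-5-(3-methylbut-2-en-1-yl)phenyl]-2-hydroxy-3-(4-hydroxyphenyl)propan-1-one
Conditions: conc. aq. HCl in MeOH (ca. 1.5 M HCl), 0 °C → rt; aq. NaHCO3 quench
Reagents that add atoms: none
Why: Acid-catalysed acetal exchange with methanol releases the three aryl MOM groups as dimethoxymethane, and dilute acid at or below ambient temperature is expected to spare the ortho-prenyl phenol from cyclisation and the α-ketol centre from enolisation.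

**Compound list**

1 | 2-methylresorcinol (2-methylbenzene-1,3-diol) | Cc1c(O)cccc1O | starting material
2 | 4,6-dibromo-2-methylbenzene-1,3-diol | Cc1c(O)c(Br)cc(Br)c1O | intermediate
3 | 1,5-dibromo-2,4-bis(methoxymethoxy)-3-methylbenzene | Cc1c(OCOC)c(Br)cc(Br)c1OCOC | intermediate
4 | prenyl bromide (1-bromo-3-methylbut-2-ene) | CC(C)=CCBr | starting material
5 | [5-bromo-2,4-bis(methoxymethoxy)-3-methylphenyl]lithium | [Li]c1cc(Br)c(OCOC)c(C)c1OCOC | intermediate (not isolated)
6 | [5-bromo-2,4-bis(methoxymethoxy)-3-methylphenyl]copper | [Cu]c1cc(Br)c(OCOC)c(C)c1OCOC | intermediate (not isolated)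
7 | 1-bromo-2,4-bis(methoxymethoxy)-3-methyl-5-(3-methylbut-2-en-1-yl)benzene | CC(C)=CCc1cc(Br)c(OCOC)c(C)c1OCOC | intermediate
8 | 3-(4-hydroxyphenyl)propanoic acid | O=C(O)CCc1ccc(O)cc1 | starting material
9 | 3-(4-hydroxyphenyl)-N-methoxy-N-methylpropanamide | CON(C)C(=O)CCc1ccc(O)cc1 | intermediate
10 | N-methoxy-3-[4-(methoxymethoxy)phenyl]-N-methylpropanamide | CON(C)C(=O)CCc1ccc(OCOC)cc1 | intermediate
11 | [2,4-bis(methoxymethoxy)-3-methyl-5-(3-methylbut-2-en-1-yl)phenyl]lithium | [Li]c1cc(CC=C(C)C)c(OCOC)c(C)c1OCOC | intermediate (not isolated)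
12 | lithium 1-[2,4-bis(methoxymethoxy)-3-methyl-5-(3-methylbut-2-en-1-yl)phenyl]-1-[methoxy(methyl)amino]-3-[4-(methoxymethoxy)phenyl]propan-1-olate (racemic tetrahedral adduct) | [Li+].[O-]C(CCc1ccc(OCOC)cc1)(N(C)OC)c1cc(CC=C(C)C)c(OCOC)c(C)c1OCOC | intermediate (not isolated)
13 | 1-[2,4-bis(methoxymethoxy)-3-methyl-5-(3-methylbut-2-en-1-yl)phenyl]-3-[4-(methoxymethoxy)phenyl]propan-1-one (tris-MOM dihydrochalcone) | CC(C)=CCc1cc(C(=O)CCc2ccc(OCOC)cc2)c(OCOC)c(C)c1OCOC | intermediate
14 | sodium (Z)-1-[2,4-bis(methoxymethoxy)-3-methyl-5-(3-methylbut-2-en-1-yl)phenyl]-3-[4-(methoxymethoxy)phenyl]prop-1-en-1-olate | CC(C)=CCc1cc(/C([O-])=C/Cc2ccc(OCOC)cc2)c(OCOC)c(C)c1OCOC.[Na+] | intermediate (not isolated)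
15 | sodium salt of the N-sulfonyl hemiaminal in which the (S)-configured C-alpha oxygen is bonded to the former oxaziridine carbon of the dichlorocamphor sultam and the sulfonamide nitrogen is anionic | CC1(C)[C@@H]2CC[C@]13CS(=O)(=O)[N-][C@]3(O[C@@H](Cc4ccc(OCOC)cc4)C(=O)c4cc(CC=C(C)C)c(OCOC)c(C)c4OCOC)C2(Cl)Cl.[Na+] | intermediate (not isolated)
16 | sodium (2S)-1-[2,4-bis(methoxymethoxy)-3-methyl-5-(3-methylbut-2-en-1-yl)phenyl]-3-[4-(methoxymethoxy)phenyl]-1-oxopropan-2-olate | CC(C)=CCc1cc(C(=O)[C@@H]([O-])Cc2ccc(OCOC)cc2)c(OCOC)c(C)c1OCOC.[Na+] | intermediate (not isolated)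
17 | (2S)-1-[2,4-bis(methoxymethoxy)-3-methyl-5-(3-methylbut-2-en-1-yl)phenyl]-2-hydroxy-3-[4-(methoxymethoxy)phenyl]propan-1-one | CC(C)=CCc1cc(C(=O)[C@@H](O)Cc2ccc(OCOC)cc2)c(OCOC)c(C)c1OCOC | intermediate
18 | Lespeflorin C5, (2S)-1-[2,4-dihydroxy-3-methyl-5-(3-methylbut-2-en-1-yl)phenyl]-2-hydroxy-3-(4-hydroxyphenyl)propan-1-one | CC(C)=CCc1cc(C(=O)[C@@H](O)Cc2ccc(O)cc2)c(O)c(C)c1O | target

**Step count and risk**

Total steps: 8. Longest linear sequence: 6 steps (steps 1, 2, 3, 6, 7 and 8 from 2-methylresorcinol); the amide branch (steps 4 and 5) joins at step 6.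

Steps most likely to fail:

Step 7. The oxygen transfer may show insufficient or inverted enantiofacial selectivity, because the ortho-alkoxy aryl enolate may chelate sodium and present itself to the reagent differently from simple aryl ketone enolates; the oxidation may also stall. Screening the parent and 8,8-dimethoxy reagents and the counter-ion is optimisation only. The fallback changes the approach to a chiral-pool acylation, sets out from 7 and comes back at 17.
- (2S)-2-hydroxy-3-(4-hydroxyphenyl)propanoic acid F1 (purchased, or made from L-tyrosine by diazotisation with retention) is coupled as in step 4 to give (2S)-2-hydroxy-3-(4-hydroxyphenyl)-N-methoxy-N-methylpropanamide F2.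
- The phenol alone is alkylated (MOMCl, K2CO3, acetone) to give (2S)-2-hydroxy-N-methoxy-3-[4-(methoxymethoxy)phenyl]-N-methylpropanamide F3.
- The secondary alcohol is silylated (Et3SiCl, imidazole, DMF) to give (2S)-N-methoxy-3-[4-(methoxymethoxy)phenyl]-N-methyl-2-(triethylsilyloxy)propanamide F4.
- Aryllithium 11, generated from 7 as in step 6, adds once to F4 at −78 °C to give (2S)-1-[2,4-bis(methoxymethoxy)-3-methyl-5-(3-methylbut-2-en-1-yl)phenyl]-3-[4-(methoxymethoxy)phenyl]-2-(triethylsilyloxy)propan-1-one F5.
- HF·pyridine in THF at 0 °C removes the silyl group and delivers 17 with the stereocentre taken from the pool.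

Step 8. The freed C4' hydroxyl may attack the protonated prenyl alkene (chroman formation), HCl or methanol may add to that alkene, or acid-catalysed enolisation may erode the configuration at C-alpha. The fallback replaces Brønsted-acid acetal exchange by Lewis-acid silyl transfer under a pyridine-type buffer, sets out from 17 and comes back at 18.
- Me3SiOTf and 2,2'-bipyridyl in MeCN (0 °C → rt) convert the three aryl MOM ethers into silyl ethers and silylate the secondary hydroxyl, giving (2S)-1-[3-methyl-5-(3-methylbut-2-en-1-yl)-2,4-bis(trimethylsilyloxy)phenyl]-2-(trimethylsilyloxy)-3-[4-(trimethylsilyloxy)phenyl]propan-1-one F6.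
- Water and a short contact with a pH 4–5 citrate buffer hydrolyse F6 to 18 without exposing the ortho-prenyl phenol to strong acid.

Step 3. The copper coupling may suffer allylic transposition (bond formation at the tertiary end of the allyl unit), or proton transfer between aryllithium 5 and unreacted 3 may scramble the halogens. The fallback builds the prenyl group by allylation and olefin metathesis, sets out from 3 and comes back at 7.
- Arylcopper 6, made from 3 as in step 3, is quenched with allyl bromide, for which both allyl termini are identical, to give 1-allyl-5-bromo-2,4-bis(methoxymethoxy)-3-methylbenzene F7.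
- Cross-metathesis of F7 with excess 2-methylbut-2-ene (second-generation Grubbs catalyst, CH2Cl2, 40 °C) gives 7.

**Further compounds**

F1 | step 7 | (2S)-2-hydroxy-3-(4-hydroxyphenyl)propanoic acid | O=C(O)[C@@H](O)Cc1ccc(O)cc1
F2 | step 7 | (2S)-2-hydroxy-3-(4-hydroxyphenyl)-N-methoxy-N-methylpropanamide | CON(C)C(=O)[C@@H](O)Cc1ccc(O)cc1
F3 | step 7 | (2S)-2-hydroxy-N-methoxy-3-[4-(methoxymethoxy)phenyl]-N-methylpropanamide | CON(C)C(=O)[C@@H](O)Cc1ccc(OCOC)cc1
F4 | step 7 | (2S)-N-methoxy-3-[4-(methoxymethoxy)phenyl]-N-methyl-2-(triethylsilyloxy)propanamide | CON(C)C(=O)[C@@H](O[Si](CC)(CC)CC)Cc1ccc(OCOC)cc1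
F5 | step 7 | (2S)-1-[2,4-bis(methoxymethoxy)-3-methyl-5-(3-methylbut-2-en-1-yl)phenyl]-3-[4-(methoxymethoxy)phenyl]-2-(triethylsilyloxy)propan-1-one | CC(C)=CCc1cc(C(=O)[C@@H](O[Si](CC)(CC)CC)Cc2ccc(OCOC)cc2)c(OCOC)c(C)c1OCOC
F6 | step 8 | (2S)-1-[3-methyl-5-(3-methylbut-2-en-1-yl)-2,4-bis(trimethylsilyloxy)phenyl]-2-(trimethylsilyloxy)-3-[4-(trimethylsilyloxy)phenyl]propan-1-one | CC(C)=CCc1cc(C(=O)[C@@H](O[Si](C)(C)C)Cc2ccc(O[Si](C)(C)C)cc2)c(O[Si](C)(C)C)c(C)c1O[Si](C)(C)C
F7 | step 3 | 1-allyl-5-bromo-2,4-bis(methoxymethoxy)-3-methylbenzene | C=CCc1cc(Br)c(OCOC)c(C)c1OCOC
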